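The dihydrofuran is read as a contracted dihydropyranone. In the furo[3,2-c]pyran-4-one core, C3 holds a carboxyl-level carbon outside the ring (C6 of ring A) and a direct bond to C3a of ring B, which is the signature of a Wolff shift in a ring-B-fused six-membered 3-diazo-4-ketone. Photolysis expels N2, C3a moves onto the former diazo carbon, and allyl alcohol intercepts the exocyclic ketene. One operation delivers the five-membered ring, the C3–C3a bond, the C3 ester handle and, after base equilibration, the 2,3-trans relationship. The precursor is a 2-aryl-3-diazo-7-methyl-2,3-dihydropyrano[4,3-b]pyran-4,5-dione bearing a silylated catechol and the C2 configuration already fixed.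

Key step: step 5

Remarks on the chemistry:
- The SMILES is read as the 2,3-trans isomer with C2 = S and C3 = S. C2 keeps one spatial arrangement from step 3 on; its descriptor reads R only in 7 and 8, where the diazo or ketene carbon outranks the aryl carbon.
- All phenols are carried as triisopropylsilyl (TIPS) ethers, which tolerate piperidine at reflux and two DBU treatments and fall together at the end.
- The ring B methyl is kept through the photolysis because a styrylpyranone would absorb the light and isomerise or dimerise. The styryl arm is attached at the ester stage, before the acidic ring A exists.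

**Step 1**
Reactants: 1 3,4-dihydroxybenzaldehyde
Product: 2 3,4-bis(triisopropylsilyloxy)benzaldehyde
Conditions: TIPSCl (2.4 equiv), imidazole, DMF, rt
Reagents that add atoms: chlorotriisopropylsilane, CC(C)[Si](Cl)(C(C)C)C(C)C
Why: Silyl ether formation on both phenols with TIPSCl and imidazole is routine, and the bulky triisopropylsilyl groups are chosen because they survive the amine bases used later.

**Step 2**
Reactants: 3 dehydroacetic acid; 2 3,4-bis(triisopropylsilyloxy)benzaldehyde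
Product: 4 3-[(2E)-3-[3,4-bis(triisopropylsilyloxy)phenyl]prop-2-enoyl]-4-hydroxy-6-methyl-2H-pyran-2-one
Conditions: piperidine (0.2 equiv), CHCl3, reflux, Dean–Stark trap
Reagents that add atoms: none
Why: Piperidine-catalysed Claisen–Schmidt condensation of the acetyl methyl of dehydroacetic acid with an aromatic aldehyde is the standard entry to 3-cinnamoyl-4-hydroxy-6-methylpyran-2-ones, the acetyl group reacting in preference to the ring methyl and dehydration giving the conjugated E enone.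

**Step 3**
Reactants: 4 3-[(2E)-3-[3,4-bis(triisopropylsilyloxy)phenyl]prop-2-enoyl]-4-hydroxy-6-methyl-2H-pyran-2-one
Product: 5 (2S)-2-[3,4-bis(triisopropylsilyloxy)phenyl]-7-methyl-2,3-dihydro-4H,5H-pyrano[4,3-b]pyran-4,5-dione
Conditions: cinchona-derived squaramide catalyst (3,5-bis(trifluoromethyl)anilino squaramide of 9-amino-9-deoxy-epi-quinidine or 9-amino-9-deoxy-epi-quinine, 10 mol%, using the pseudo-enantiomer that gives 2S), PhMe, 0 °C
Reagents that add atoms: none
Why: Enantioselective intramolecular oxa-Michael addition (6-endo-trig) under bifunctional squaramide–tertiary amine catalysis, the mode used to close 2'-hydroxychalcones to flavanones: the quinuclidine takes the acidic enol proton, the squaramide N–H pair binds the enone carbonyl, and O–C bond formation on the Si face of the β-carbon sets C2 as S (the pseudo-enantiomer that gives this sense is chosen by trial).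

**Step 4**
Reactants: 5 (2S)-2-[3,4-bis(triisopropylsilyloxy)phenyl]-7-methyl-2,3-dihydro-4H,5H-pyrano[4,3-b]pyran-4,5-dione
Product: 7 (2R)-2-[3,4-bis(triisopropylsilyloxy)phenyl]-3-diazo-7-methyl-2,3-dihydro-4H,5H-pyrano[4,3-b]pyran-4,5-dione, via trifluoroacetyl ketone 6 (not isolated)
Conditions: LiN(SiMe3)2, THF, −78 °C; CF3CO2CH2CF3, −78 °C; AcOH; then p-ABSA, Et3N, H2O, MeCN, rt
Reagents that add atoms: 4-acetamidobenzenesulfonyl azide (p-ABSA), CC(=O)Nc1ccc(cc1)S(=O)(=O)N=[N+]=[N-]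
Why: Regitz-type detrifluoroacetylative diazo transfer: the C3 enolate is formed kinetically at −78 °C and trapped at once as the trifluoroacetyl ketone before it can expel the ring oxygen, and the sulfonyl azide then delivers N2 to the 1,3-dicarbonyl with loss of the trifluoroacetyl group, leaving C2 untouched.

**Step 5**
Reactants: 7 (2R)-2-[3,4-bis(triisopropylsilyloxy)phenyl]-3-diazo-7-methyl-2,3-dihydro-4H,5H-pyrano[4,3-b]pyran-4,5-dione
Product: 10 allyl (2S,3S)-2-[3,4-bis(triisopropylsilyloxy)phenyl]-6-methyl-4-oxo-2,3-dihydro-4H-furo[3,2-c]pyran-3-carboxylate, via ketene 8 (not isolated), via cis ester 9 (not isolated)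
Conditions: hν (405 nm LED), allyl alcohol (10 equiv), CH2Cl2, 10 °C; then DBU (0.3 equiv), rt
Reagents that add atoms: allyl alcohol, C=CCO
Why: Direct excitation of the diazoketone, whose C=N2 and C=O are held s-cis by the ring, releases N2 with concerted 1,2-shift of C4a (the ring B carbon) from the ketone carbon to the diazo carbon, giving ketene 8 exocyclic at C3; allyl alcohol adds to the ketene and the ester enol ketonises. The closest known reaction is the photochemical Wolff ring contraction of 3-diazochroman-4-ones to 2,3-dihydrobenzofuran-3-carboxylates. The five-membered ring is not closed by a cyclisation: it results from ring contraction (six to five) through the new C3–C3a bond, which sidesteps a disfavoured 5-endo-trig closure. The new stereocentre C3 is set under thermodynamic control: DBU equilibrates the ester α-carbon and the untouched C2 aryl group directs the ester trans, while ring opening by β-elimination is not a threat because the C2–O1 bond lies in the nodal plane of the exocyclic enolate. The step needs the Wolff shift to outrun the 1,2-hydride shift from C2 and O–H insertion of a free carbene, which the locked s-cis geometry and singlet excitation secure; 405 nm light reaches the diazo n–π* band but not the 2-pyranone chromophore, and the ring B methyl is light-silent where a styryl group would not be.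

**Step 6**
Reactants: 11 4-hydroxybenzaldehyde
Product: 12 4-(triisopropylsilyloxy)benzaldehyde
Conditions: TIPSCl (1.2 equiv), imidazole, DMF, rt
Reagents that add atoms: chlorotriisopropylsilane, CC(C)[Si](Cl)(C(C)C)C(C)C
Why: Routine phenol silylation gives the non-enolisable aldehyde partner in the same protecting group as the catechol, so that one fluoride treatment clears all three at the end.

**Step 7**
Reactants: 10 allyl (2S,3S)-2-[3,4-bis(triisopropylsilyloxy)phenyl]-6-methyl-4-oxo-2,3-dihydro-4H-furo[3,2-c]pyran-3-carboxylate; 12 4-(triisopropylsilyloxy)benzaldehyde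
Product: 13 allyl (2S,3S)-2-[3,4-bis(triisopropylsilyloxy)phenyl]-6-{2-hydroxy-2-[4-(triisopropylsilyloxy)phenyl]ethyl}-4-oxo-2,3-dihydro-4H-furo[3,2-c]pyran-3-carboxylate (both carbinol epimers)
Conditions: LiN(SiMe3)2 (1.05 equiv), THF, −78 °C; then 12, −78 °C; AcOH
Reagents that add atoms: none
Why: Vinylogous aldol addition of the lithium dienolate generated at the ring B methyl, as practised on 4-alkoxy-6-methyl-2-pyranones; the methyl is more acidic and far more accessible than the hindered tertiary C3–H, and the new carbinol centre is formed unselectively because the next step removes it.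

**Step 8**
Reactants: 13 allyl (2S,3S)-2-[3,4-bis(triisopropylsilyloxy)phenyl]-6-{2-hydroxy-2-[4-(triisopropylsilyloxy)phenyl]ethyl}-4-oxo-2,3-dihydro-4H-furo[3,2-c]pyran-3-carboxylate
Product: 15 allyl (2S,3S)-2-[3,4-bis(triisopropylsilyloxy)phenyl]-4-oxo-6-{(E)-2-[4-(triisopropylsilyloxy)phenyl]ethenyl}-2,3-dihydro-4H-furo[3,2-c]pyran-3-carboxylate, via mesylate 14 (not isolated)
Conditions: MsCl, Et3N, CH2Cl2, 0 °C; then DBU, rt
Reagents that add atoms: none
Why: Aldol dehydration by mesylation and E1cB elimination through the acidic CH2 next to C6 gives the conjugated styryl unit in its more stable E geometry, while DBU keeps C3 at the trans equilibrium.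

**Step 9**
Reactants: 15 allyl (2S,3S)-2-[3,4-bis(triisopropylsilyloxy)phenyl]-4-oxo-6-{(E)-2-[4-(triisopropylsilyloxy)phenyl]ethenyl}-2,3-dihydro-4H-furo[3,2-c]pyran-3-carboxylate
Product: 16 (2S,3S)-2-[3,4-bis(triisopropylsilyloxy)phenyl]-4-oxo-6-{(E)-2-[4-(triisopropylsilyloxy)phenyl]ethenyl}-2,3-dihydro-4H-furo[3,2-c]pyran-3-carboxylic acid
Conditions: Pd(PPh3)4 (5 mol%), morpholine, THF, rt; aqueous citric acid work-up
Reagents that add atoms: none
Why: Tsuji–Trost deallylation: zerovalent palladium ionises the allyl ester and morpholine accepts the allyl group under near-neutral conditions that spare both lactones, the silyl ethers, the styryl alkene and both stereocentres.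

**Step 10**
Reactants: 16 (2S,3S)-2-[3,4-bis(triisopropylsilyloxy)phenyl]-4-oxo-6-{(E)-2-[4-(triisopropylsilyloxy)phenyl]ethenyl}-2,3-dihydro-4H-furo[3,2-c]pyran-3-carboxylic acid; 17 2,2,6-trimethyl-4H-1,3-dioxin-4-one
Product: 19 6-{2-[(2S,3S)-2-[3,4-bis(triisopropylsilyloxy)phenyl]-4-oxo-6-{(E)-2-[4-(triisopropylsilyloxy)phenyl]ethenyl}-2,3-dihydro-4H-furo[3,2-c]pyran-3-yl]-2-oxoethyl}-2,2-dimethyl-4H-1,3-dioxin-4-one, via acyl imidazole 18 (not isolated)
Conditions: CDI (1.2 equiv), THF, rt; then added to 17 + LiN(SiMe3)2 (3 equiv each), THF, −78 °C; AcOH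
Reagents that add atoms: none
Why: Claisen-type γ-acylation of the lithium dienolate of the dioxinone with an acyl imidazole is a standard route to β-keto dioxinones, and the product is deprotonated at its doubly activated CH2 as soon as it forms, which keeps base away from C3.

**Step 11**
Reactants: 19 6-{2-[(2S,3S)-2-[3,4-bis(triisopropylsilyloxy)phenyl]-4-oxo-6-{(E)-2-[4-(triisopropylsilyloxy)phenyl]ethenyl}-2,3-dihydro-4H-furo[3,2-c]pyran-3-yl]-2-oxoethyl}-2,2-dimethyl-4H-1,3-dioxin-4-one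
Product: 21 (2S,3S)-2-[3,4-bis(triisopropylsilyloxy)phenyl]-3-(4-hydroxy-2-oxo-2H-pyran-6-yl)-6-{(E)-2-[4-(triisopropylsilyloxy)phenyl]ethenyl}-2,3-dihydro-4H-furo[3,2-c]pyran-4-one, via acylketene 20 (not isolated)
Conditions: PhMe, 110 °C
Reagents that add atoms: none
Why: Thermal retro-[4+2] fragmentation of the dioxinone expels acetone and the acylketene is captured by the enol oxygen of the neighbouring ketone to close ring A as a 4-hydroxy-2-pyranone; C3, now flanked by two pyranones, may equilibrate in the heat and settles trans to the C2 aryl group.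

**Step 12**
Reactants: 21 (2S,3S)-2-[3,4-bis(triisopropylsilyloxy)phenyl]-3-(4-hydroxy-2-oxo-2H-pyran-6-yl)-6-{(E)-2-[4-(triisopropylsilyloxy)phenyl]ethenyl}-2,3-dihydro-4H-furo[3,2-c]pyran-4-one
Product: 22 (2S,3S)-2-(3,4-dihydroxyphenyl)-3-(4-hydroxy-2-oxo-2H-pyran-6-yl)-6-[(E)-2-(4-hydroxyphenyl)ethenyl]-2,3-dihydro-4H-furo[3,2-c]pyran-4-one
Conditions: Bu4NF, AcOH (1:1.5), THF, 0 °C
Reagents that add atoms: none
Why: Fluoride cleavage of the three aryl silyl ethers, buffered with acetic acid so that no phenoxide arises that could open the C2–O1 bond through a quinone methide and erase C2, gives the target with both stereocentres as set.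

**Compound list**

1 | 3,4-dihydroxybenzaldehyde | O=Cc1ccc(O)c(O)c1 | starting material
2 | 3,4-bis(triisopropylsilyloxy)benzaldehyde | O=Cc1ccc(O[Si](C(C)C)(C(C)C)C(C)C)c(O[Si](C(C)C)(C(C)C)C(C)C)c1 | intermediate
3 | dehydroacetic acid (3-acetyl-4-hydroxy-6-methyl-2H-pyran-2-one) | CC(=O)c1c(O)cc(C)oc1=O | starting material
4 | 3-[(2E)-3-[3,4-bis(triisopropylsilyloxy)phenyl]prop-2-enoyl]-4-hydroxy-6-methyl-2H-pyran-2-one | Cc1cc(O)c(C(=O)/C=C/c2ccc(O[Si](C(C)C)(C(C)C)C(C)C)c(O[Si](C(C)C)(C(C)C)C(C)C)c2)c(=O)o1 | intermediate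
5 | (2S)-2-[3,4-bis(triisopropylsilyloxy)phenyl]-7-methyl-2,3-dihydro-4H,5H-pyrano[4,3-b]pyran-4,5-dione | Cc1cc2O[C@@H](CC(=O)c2c(=O)o1)c1ccc(O[Si](C(C)C)(C(C)C)C(C)C)c(O[Si](C(C)C)(C(C)C)C(C)C)c1 | intermediate
6 | (2S)-2-[3,4-bis(triisopropylsilyloxy)phenyl]-7-methyl-3-(trifluoroacetyl)-2,3-dihydro-4H,5H-pyrano[4,3-b]pyran-4,5-dione (enolised, C3 undefined) | Cc1cc2O[C@@H](C(C(=O)C(F)(F)F)C(=O)c2c(=O)o1)c1ccc(O[Si](C(C)C)(C(C)C)C(C)C)c(O[Si](C(C)C)(C(C)C)C(C)C)c1 | intermediate (not isolated)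
7 | (2R)-2-[3,4-bis(triisopropylsilyloxy)phenyl]-3-diazo-7-methyl-2,3-dihydro-4H,5H-pyrano[4,3-b]pyran-4,5-dione | Cc1cc2O[C@@H](C(=[N+]=[N-])C(=O)c2c(=O)o1)c1ccc(O[Si](C(C)C)(C(C)C)C(C)C)c(O[Si](C(C)C)(C(C)C)C(C)C)c1 | intermediate
8 | (2R)-2-[3,4-bis(triisopropylsilyloxy)phenyl]-6-methyl-3-(oxomethylidene)-2,3-dihydro-4H-furo[3,2-c]pyran-4-one (ketene) | O=C=C1c2c(cc(C)oc2=O)O[C@@H]1c1ccc(O[Si](C(C)C)(C(C)C)C(C)C)c(O[Si](C(C)C)(C(C)C)C(C)C)c1 | intermediate (not isolated)
9 | allyl (2S,3R)-2-[3,4-bis(triisopropylsilyloxy)phenyl]-6-methyl-4-oxo-2,3-dihydro-4H-furo[3,2-c]pyran-3-carboxylate (cis) | C=CCOC(=O)[C@@H]1c2c(cc(C)oc2=O)O[C@@H]1c1ccc(O[Si](C(C)C)(C(C)C)C(C)C)c(O[Si](C(C)C)(C(C)C)C(C)C)c1 | intermediate (not isolated)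
10 | allyl (2S,3S)-2-[3,4-bis(triisopropylsilyloxy)phenyl]-6-methyl-4-oxo-2,3-dihydro-4H-furo[3,2-c]pyran-3-carboxylate (trans) | C=CCOC(=O)[C@H]1c2c(cc(C)oc2=O)O[C@@H]1c1ccc(O[Si](C(C)C)(C(C)C)C(C)C)c(O[Si](C(C)C)(C(C)C)C(C)C)c1 | intermediate
11 | 4-hydroxybenzaldehyde | O=Cc1ccc(O)cc1 | starting material
12 | 4-(triisopropylsilyloxy)benzaldehyde | O=Cc1ccc(O[Si](C(C)C)(C(C)C)C(C)C)cc1 | intermediate
13 | allyl (2S,3S)-2-[3,4-bis(triisopropylsilyloxy)phenyl]-6-{2-hydroxy-2-[4-(triisopropylsilyloxy)phenyl]ethyl}-4-oxo-2,3-dihydro-4H-furo[3,2-c]pyran-3-carboxylate (carbinol epimers) | C=CCOC(=O)[C@H]1c2c(cc(CC(O)c3ccc(O[Si](C(C)C)(C(C)C)C(C)C)cc3)oc2=O)O[C@@H]1c1ccc(O[Si](C(C)C)(C(C)C)C(C)C)c(O[Si](C(C)C)(C(C)C)C(C)C)c1 | intermediate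
14 | allyl (2S,3S)-2-[3,4-bis(triisopropylsilyloxy)phenyl]-6-{2-(methanesulfonyloxy)-2-[4-(triisopropylsilyloxy)phenyl]ethyl}-4-oxo-2,3-dihydro-4H-furo[3,2-c]pyran-3-carboxylate | C=CCOC(=O)[C@H]1c2c(cc(CC(OS(C)(=O)=O)c3ccc(O[Si](C(C)C)(C(C)C)C(C)C)cc3)oc2=O)O[C@@H]1c1ccc(O[Si](C(C)C)(C(C)C)C(C)C)c(O[Si](C(C)C)(C(C)C)C(C)C)c1 | intermediate (not isolated)
15 | allyl (2S,3S)-2-[3,4-bis(triisopropylsilyloxy)phenyl]-4-oxo-6-{(E)-2-[4-(triisopropylsilyloxy)phenyl]ethenyl}-2,3-dihydro-4H-furo[3,2-c]pyran-3-carboxylate | C=CCOC(=O)[C@H]1c2c(cc(/C=C/c3ccc(O[Si](C(C)C)(C(C)C)C(C)C)cc3)oc2=O)O[C@@H]1c1ccc(O[Si](C(C)C)(C(C)C)C(C)C)c(O[Si](C(C)C)(C(C)C)C(C)C)c1 | intermediate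
16 | (2S,3S)-2-[3,4-bis(triisopropylsilyloxy)phenyl]-4-oxo-6-{(E)-2-[4-(triisopropylsilyloxy)phenyl]ethenyl}-2,3-dihydro-4H-furo[3,2-c]pyran-3-carboxylic acid | OC(=O)[C@H]1c2c(cc(/C=C/c3ccc(O[Si](C(C)C)(C(C)C)C(C)C)cc3)oc2=O)O[C@@H]1c1ccc(O[Si](C(C)C)(C(C)C)C(C)C)c(O[Si](C(C)C)(C(C)C)C(C)C)c1 | intermediate
17 | 2,2,6-trimethyl-4H-1,3-dioxin-4-one | CC1=CC(=O)OC(C)(C)O1 | starting material
18 | 1-{[(2S,3S)-2-[3,4-bis(triisopropylsilyloxy)phenyl]-4-oxo-6-{(E)-2-[4-(triisopropylsilyloxy)phenyl]ethenyl}-2,3-dihydro-4H-furo[3,2-c]pyran-3-yl]carbonyl}imidazole | O=C(n1ccnc1)[C@H]1c2c(cc(/C=C/c3ccc(O[Si](C(C)C)(C(C)C)C(C)C)cc3)oc2=O)O[C@@H]1c1ccc(O[Si](C(C)C)(C(C)C)C(C)C)c(O[Si](C(C)C)(C(C)C)C(C)C)c1 | intermediate (not isolated)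
19 | 6-{2-[(2S,3S)-2-[3,4-bis(triisopropylsilyloxy)phenyl]-4-oxo-6-{(E)-2-[4-(triisopropylsilyloxy)phenyl]ethenyl}-2,3-dihydro-4H-furo[3,2-c]pyran-3-yl]-2-oxoethyl}-2,2-dimethyl-4H-1,3-dioxin-4-one | CC1(C)OC(CC(=O)[C@H]2c3c(cc(/C=C/c4ccc(O[Si](C(C)C)(C(C)C)C(C)C)cc4)oc3=O)O[C@@H]2c2ccc(O[Si](C(C)C)(C(C)C)C(C)C)c(O[Si](C(C)C)(C(C)C)C(C)C)c2)=CC(=O)O1 | intermediate
20 | 5-[(2S,3S)-2-[3,4-bis(triisopropylsilyloxy)phenyl]-4-oxo-6-{(E)-2-[4-(triisopropylsilyloxy)phenyl]ethenyl}-2,3-dihydro-4H-furo[3,2-c]pyran-3-yl]-3,5-dioxopent-1-en-1-one (acylketene) | O=C=CC(=O)CC(=O)[C@H]1c2c(cc(/C=C/c3ccc(O[Si](C(C)C)(C(C)C)C(C)C)cc3)oc2=O)O[C@@H]1c1ccc(O[Si](C(C)C)(C(C)C)C(C)C)c(O[Si](C(C)C)(C(C)C)C(C)C)c1 | intermediate (not isolated)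
21 | (2S,3S)-2-[3,4-bis(triisopropylsilyloxy)phenyl]-3-(4-hydroxy-2-oxo-2H-pyran-6-yl)-6-{(E)-2-[4-(triisopropylsilyloxy)phenyl]ethenyl}-2,3-dihydro-4H-furo[3,2-c]pyran-4-one | O=c1cc(O)cc([C@H]2c3c(cc(/C=C/c4ccc(O[Si](C(C)C)(C(C)C)C(C)C)cc4)oc3=O)O[C@@H]2c2ccc(O[Si](C(C)C)(C(C)C)C(C)C)c(O[Si](C(C)C)(C(C)C)C(C)C)c2)o1 | intermediate
22 | (2S,3S)-2-(3,4-dihydroxyphenyl)-3-(4-hydroxy-2-oxo-2H-pyran-6-yl)-6-[(E)-2-(4-hydroxyphenyl)ethenyl]-2,3-dihydro-4H-furo[3,2-c]pyran-4-one | O=c1cc(O)cc([C@H]2c3c(cc(/C=C/c4ccc(O)cc4)oc3=O)O[C@@H]2c2ccc(O)c(O)c2)o1 | target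

**Step count**

Total: 12 steps. Longest linear sequence: 11 steps (steps 1–5 and 7–12, from 3,4-dihydroxybenzaldehyde).

**Steps most likely to fail**

Step 5. The carbene channel may compete with the concerted shift, through 1,2-hydride shift from the benzylic, oxygen-bearing C2 or O–H insertion into allyl alcohol, or the pyranone chromophore may take part in the photochemistry, so that little ketene is formed. The fallback builds the same ester by oxidative [3+2] annulation and resolution, without diazo chemistry. It sets out from aldehyde 2, which is olefinated with allyl diethylphosphonoacetate (LiCl, DBU, MeCN; Horner–Wadsworth–Emmons) to allyl (2E)-3-[3,4-bis(triisopropylsilyloxy)phenyl]prop-2-enoate F1. Commercial 4-hydroxy-6-methyl-2H-pyran-2-one and F1 are then joined with Mn(OAc)3·2H2O in AcOH at 70 °C. The trivalent manganese enolate gives a radical that adds to the α-carbon of the cinnamate, the benzylic radical is oxidised to the cation, and the enol oxygen closes the dihydrofuran. This should give the trans ester as a racemate, that is 10 together with its enantiomer, allyl (2R,3R)-2-[3,4-bis(triisopropylsilyloxy)phenyl]-6-methyl-4-oxo-2,3-dihydro-4H-furo[3,2-c]pyran-3-carboxylate F2. Preparative chiral SFC removes F2 and the route is rejoined at 10.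

Step 3. Ring closure may be incomplete or reversible: the chelated open enol may be favoured with the electron-rich aryl group, and every catalysed reopening erodes the enantiomeric excess. The fallback forms the C2–aryl bond irreversibly in place of the C2–O bond. It sets out from dehydroacetic acid 3, which with DMF dimethyl acetal (PhMe, 80 °C) should give the enaminone 3-[(2E)-3-(dimethylamino)prop-2-enoyl]-4-hydroxy-6-methyl-2H-pyran-2-one F3. Acid (AcOH, cat. H2SO4, 80 °C) closes it to 7-methyl-4H,5H-pyrano[4,3-b]pyran-4,5-dione F4. Commercial 4-bromocatechol is silylated (TIPSCl, imidazole, DMF) to 4-bromo-1,2-bis(triisopropylsilyloxy)benzene F5 and converted (n-BuLi, THF, −78 °C; B(OiPr)3; aqueous NH4Cl) into [3,4-bis(triisopropylsilyloxy)phenyl]boronic acid F6. Asymmetric conjugate addition of F6 to F4 follows, under Pd(OCOCF3)2, 4-tert-butyl-2-(pyridin-2-yl)-4,5-dihydrooxazole ligand, NH4PF6 and H2O in ClCH2CH2Cl at 60 °C. This divalent palladium catalysis is established for chromone-to-flavanone arylation; the ligand enantiomer is chosen for 2S. It should give 5 under base-free conditions that cannot reopen the ring, and the route is rejoined at 5.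

Step 4. The C2 configuration may erode by reversible β-elimination of the ring oxygen from the C3 enolate (lithium enolate or the triethylammonium diketonate) before the diazo group is in place. The fallback replaces asymmetric catalysis by resolution after the centre is locked. It sets out from chalcone 4, which is closed without chiral control (Et3N, EtOH, 60 °C) to 5 together with its enantiomer, (2R)-2-[3,4-bis(triisopropylsilyloxy)phenyl]-7-methyl-2,3-dihydro-4H,5H-pyrano[4,3-b]pyran-4,5-dione F7. The same diazo transfer passes through 6 and its enantiomer, the (2R)-trifluoroacetyl ketone F8. It gives 7 together with its enantiomer, (2S)-2-[3,4-bis(triisopropylsilyloxy)phenyl]-3-diazo-7-methyl-2,3-dihydro-4H,5H-pyrano[4,3-b]pyran-4,5-dione F9. The diazoketone has no proton at C3 and cannot racemise, so preparative chiral SFC removes F9 and the route is rejoined at 7.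

**Further compounds**

F1 | step 5 | allyl (2E)-3-[3,4-bis(triisopropylsilyloxy)phenyl]prop-2-enoate | C=CCOC(=O)/C=C/c1ccc(O[Si](C(C)C)(C(C)C)C(C)C)c(O[Si](C(C)C)(C(C)C)C(C)C)c1
F2 | step 5 | allyl (2R,3R)-2-[3,4-bis(triisopropylsilyloxy)phenyl]-6-methyl-4-oxo-2,3-dihydro-4H-furo[3,2-c]pyran-3-carboxylate | C=CCOC(=O)[C@@H]1c2c(cc(C)oc2=O)O[C@H]1c1ccc(O[Si](C(C)C)(C(C)C)C(C)C)c(O[Si](C(C)C)(C(C)C)C(C)C)c1
F3 | step 3 | 3-[(2E)-3-(dimethylamino)prop-2-enoyl]-4-hydroxy-6-methyl-2H-pyran-2-one | CN(C)/C=C/C(=O)c1c(O)cc(C)oc1=O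
F4 | step 3 | 7-methyl-4H,5H-pyrano[4,3-b]pyran-4,5-dione | CC1=CC2=C(C(=O)O1)C(=O)C=CO2
F5 | step 3 | 4-bromo-1,2-bis(triisopropylsilyloxy)benzene | Brc1ccc(O[Si](C(C)C)(C(C)C)C(C)C)c(O[Si](C(C)C)(C(C)C)C(C)C)c1
F6 | step 3 | [3,4-bis(triisopropylsilyloxy)phenyl]boronic acid | OB(O)c1ccc(O[Si](C(C)C)(C(C)C)C(C)C)c(O[Si](C(C)C)(C(C)C)C(C)C)c1
F7 | step 4 | (2R)-2-[3,4-bis(triisopropylsilyloxy)phenyl]-7-methyl-2,3-dihydro-4H,5H-pyrano[4,3-b]pyran-4,5-dione | Cc1cc2O[C@H](CC(=O)c2c(=O)o1)c1ccc(O[Si](C(C)C)(C(C)C)C(C)C)c(O[Si](C(C)C)(C(C)C)C(C)C)c1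
F8 | step 4 | (2R)-2-[3,4-bis(triisopropylsilyloxy)phenyl]-7-methyl-3-(trifluoroacetyl)-2,3-dihydro-4H,5H-pyrano[4,3-b]pyran-4,5-dione | Cc1cc2O[C@H](C(C(=O)C(F)(F)F)C(=O)c2c(=O)o1)c1ccc(O[Si](C(C)C)(C(C)C)C(C)C)c(O[Si](C(C)C)(C(C)C)C(C)C)c1
F9 | step 4 | (2S)-2-[3,4-bis(triisopropylsilyloxy)phenyl]-3-diazo-7-methyl-2,3-dihydro-4H,5H-pyrano[4,3-b]pyran-4,5-dione | Cc1cc2O[C@H](C(=[N+]=[N-])C(=O)c2c(=O)o1)c1ccc(O[Si](C(C)C)(C(C)C)C(C)C)c(O[Si](C(C)C)(C(C)C)C(C)C)c1
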